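**Retrosynthetic overview**

1. Galbinic acid ⇐ light-induced removal of two o-nitrobenzyl-type groups from 22: an (S)-1-(2-nitrophenyl)ethyl acetal that holds the lactol carbon in the (S) configuration, and a 2-nitrobenzyl ether on the ring A phenol. The CH2OAc group comes from an aryl bromide by Stille hydroxymethylation and acetylation.
2. Seven-membered depsidone lactone ⇐ diaryl ether seco-acid (TFAA lactonisation), with the chiral acetal installed in the same pot.
3. Diaryl ether ⇐ SNAr of the phthalide phenol 16 on the fluoro-benzoate 5 (ring A from 2,6-difluoro-4-methylbenzaldehyde).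
4. Key step: ring B and its γ-lactone ring are made together from α-bromotetronic acid MOM ether and a 4,4-diethoxybut-2-ynoate by silyloxyfuran Diels–Alder reaction, ring-opening aromatisation and pseudo-ester lactonisation.
5. Ring order: ring A (bought) → ring B plus γ-lactone (one operation) → seven-membered ring.

Assumption: the only stereocentre is the lactol carbon, (S) in the given SMILES; because it can epimerise by ring–chain tautomerism, it is carried as a configurationally stable acetal and released last under neutral aprotic conditions. Ring A is the methyl/formyl-bearing ring; ring B is the hexasubstituted ring.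

**Route**

Step 1
Reactants: 1 2,6-difluoro-4-methylbenzaldehyde
Product: 4 tert-butyl 2,4-difluoro-3-formyl-6-methylbenzoate, via lithium amino alkoxide 2 (not isolated), via ring-lithiated alkoxide 3 (not isolated)
Conditions: MeNHCH2CH2NMe2, n-BuLi, THF, −78 °C; then 1; s-BuLi, −78 °C; Boc2O, −78 °C to rt; 1 M HCl
Reagents that add atoms: di-tert-butyl dicarbonate CC(C)(C)OC(=O)OC(=O)OC(C)(C)C
Why: Comins in situ protection of the aldehyde as an α-amino alkoxide permits directed ortho-lithiation next to fluorine (the two ring C–H sites are equivalent by symmetry), and the aryllithium is acylated by Boc2O to the tert-butyl ester.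

Step 2
Reactants: 4 tert-butyl 2,4-difluoro-3-formyl-6-methylbenzoate
Product: 5 tert-butyl 2-fluoro-3-formyl-6-methyl-4-[(2-nitrophenyl)methoxy]benzoate
Conditions: 2-nitrobenzyl alcohol, Cs2CO3, DMF, 0 °C to rt
Reagents that add atoms: 2-nitrobenzyl alcohol OCc1ccccc1[N+](=O)[O-]
Why: Nucleophilic aromatic substitution (addition–elimination) occurs at the 4-fluorine, which is para to the ester and open on one side, rather than at the 2-fluorine wedged between the formyl and tert-butyl ester groups.

Step 3
Reactants: 6 3,3-diethoxyprop-1-yne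
Product: 9 trimethylsilyl 4,4-diethoxybut-2-ynoate, via lithium acetylide 7 (not isolated), via lithium ynoate 8 (not isolated)
Conditions: n-BuLi, THF, −78 °C; CO2; TMSCl, −78 °C to rt; distil
Reagents that add atoms: carbon dioxide O=C=O; chlorotrimethylsilane C[Si](C)(C)Cl
Why: Carboxylation of a lithium acetylide followed by O-silylation of the carboxylate gives the silyl ynoate without exposing the acetal to acid.

Step 4
Reactants: 10 3-bromo-4-hydroxyfuran-2(5H)-one (α-bromotetronic acid)
Product: 11 3-bromo-4-(methoxymethoxy)furan-2(5H)-one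
Conditions: MOMCl, iPr2NEt, CH2Cl2, 0 °C
Reagents that add atoms: chloromethyl methyl ether COCCl
Why: The tetronic acid is a vinylogous carboxylic acid and is O-alkylated at O-4 by the hard electrophile (C-3 is blocked by bromine), which fixes this oxygen as a non-migrating ether for the later diaryl ether formation.

Step 5
Reactants: 11 3-bromo-4-(methoxymethoxy)furan-2(5H)-one; 9 trimethylsilyl 4,4-diethoxybut-2-ynoate
Product: 16 6-bromo-3-ethoxy-4,7-dihydroxy-5-(methoxymethoxy)-2-benzofuran-1(3H)-one (racemic at C-3), via silyloxyfuran 12 (not isolated), via oxanorbornadiene 13 (not isolated), via bis-silyl arene 14 (not isolated), via hydroxy acid 15 (not isolated)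
Conditions: TMSOTf, Et3N, CH2Cl2, 0 °C; 9, toluene, 90 °C; then EtOH, PPTS (cat.), 40 °C
Reagents that add atoms: none
Why: Proposed new method: soft enolisation gives the electron-rich 2-silyloxyfuran, whose free C-5 (pushed by both the 2-siloxy and the 4-alkoxy group) bonds to the β-carbon of the ynoate in a Diels–Alder reaction, the 7-oxanorbornadiene opens at the silyl ketal bridgehead and aromatises to the hydroquinone (carboxyl next to the former carbonyl oxygen, acetal next to the former ring oxygen, which becomes the free phenol), and ethanolysis of the silyl groups lets the acid close on the ortho acetal as the pseudo-ester, so the benzene ring and the γ-lactone form in one operation; the closest known chemistry is the Brownbridge–Chan hydroquinone synthesis from 2-trimethylsilyloxyfuran and acetylenic esters and the spontaneous cyclisation of 2-(dialkoxymethyl)benzoic acids, and C-3 is formed racemic and reset in step 7.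

Step 6
Reactants: 16 6-bromo-3-ethoxy-4,7-dihydroxy-5-(methoxymethoxy)-2-benzofuran-1(3H)-one; 5 tert-butyl 2-fluoro-3-formyl-6-methyl-4-[(2-nitrophenyl)methoxy]benzoate
Product: 17 tert-butyl 2-{[6-bromo-3-ethoxy-7-hydroxy-5-(methoxymethoxy)-1-oxo-1,3-dihydro-2-benzofuran-4-yl]oxy}-3-formyl-6-methyl-4-[(2-nitrophenyl)methoxy]benzoate (racemic at C-3)
Conditions: Cs2CO3, DMSO (degassed), 60 °C
Reagents that add atoms: none
Why: Nucleophilic aromatic substitution at the only remaining fluorine of 5, activated by the ortho formyl and ortho ester groups, takes place through the 4-phenoxide of 16, because the 7-OH is hydrogen-bonded to the lactone carbonyl and flanked by bromine and the neighbouring oxygen is a MOM ether that cannot migrate.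

Step 7
Reactants: 17 diaryl ether from step 6
Product: 20 bromo-depsidone (S,S)-acetal (seven-membered lactone closed; (S)-1-(2-nitrophenyl)ethyl acetal at the (S)-lactol carbon; 2-nitrobenzyl ether on ring A; Br where CH2OAc will stand), via seco acid lactol 18 (not isolated), via lactol trifluoroacetate 19 (not isolated)
Conditions: TFA/H2O 9:1, 40 °C; evaporate; TFAA, toluene, rt; evaporate; (S)-1-(2-nitrophenyl)ethanol, 4 Å MS, CH2Cl2, rt to 40 °C; aq. NaHCO3; chromatography
Reagents that add atoms: (S)-1-(2-nitrophenyl)ethanol C[C@H](O)c1ccccc1[N+](=O)[O-]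
Why: Aqueous TFA cleaves the tert-butyl ester, the MOM ether and the ethyl pseudo-ester, TFAA then activates the hindered benzoic acid for lactonisation onto the only phenol within reach (established TFAA depsidone closure) and turns the lactol into its trifluoroacetate, which the chiral alcohol displaces through the phthalidyl oxocarbenium ion; the acetal carbon forms as both epimers (about 1:1, thermodynamic), the (S,S)-diastereomer 20 is separated by chromatography (configuration by X-ray, bromine as heavy atom) and the other epimer is re-equilibrated with catalytic TFA and recycled.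

Step 8
Reactants: 20 bromo-depsidone (S,S)-acetal
Product: 21 hydroxymethyl-depsidone (S,S)-acetal (CH2OH in place of Br)
Conditions: Bu3SnCH2OH, Pd(PPh3)4 (10 mol%), 1,4-dioxane, 90 °C
Reagents that add atoms: (tributylstannyl)methanol CCCC[Sn](CCCC)(CCCC)CO
Why: Kosugi–Migita–Stille hydroxymethylation (oxidative addition of zerovalent palladium into the aryl bromide, then transmetallation) runs under neutral conditions that leave the lactones, acetal, aldehyde and nitro groups intact and do not touch the acetal stereocentre.

Step 9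
Reactants: 21 hydroxymethyl-depsidone (S,S)-acetal
Product: 22 doubly caged galbinic acid (CH2OAc installed; lactol as (S)-1-(2-nitrophenyl)ethyl acetal; ring A phenol as 2-nitrobenzyl ether)
Conditions: Ac2O (1.1 equiv), pyridine, CH2Cl2, −20 to 0 °C
Reagents that add atoms: acetic anhydride CC(=O)OC(C)=O
Why: O-Acetylation of the primary benzylic alcohol is far faster than that of the adjacent phenol, which is hydrogen-bonded to the lactone carbonyl and flanked on both sides, and the cold, weakly basic medium avoids o-quinone methide formation.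

Step 10
Reactants: 22 doubly caged galbinic acid
Product: 23 galbinic acid, (S) at the lactol carbon
Conditions: hν (365 nm), MeCN (degassed, dilute), 0 °C; evaporate cold; triturate
Reagents that add atoms: none
Why: o-Nitrobenzyl photocleavage (intramolecular hydrogen abstraction by the excited nitro group) releases the phenol and the lactol while the C–O bond at the stereocentre is never broken, so the (S) configuration is retained, and the neutral, aprotic, cold medium suppresses ring–chain epimerisation.

**Compound list**

1 | 2,6-difluoro-4-methylbenzaldehyde | Cc1cc(F)c(C=O)c(F)c1 | starting material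
2 | lithium α-amino alkoxide of 1 (adduct with lithium N,N,N'-trimethylethylenediamide; racemic) | Cc1cc(F)c(C(O[Li])N(C)CCN(C)C)c(F)c1 | intermediate
3 | 3-lithio derivative of 2 (racemic) | Cc1cc(F)c(C(O[Li])N(C)CCN(C)C)c(F)c1[Li] | intermediate
4 | tert-butyl 2,4-difluoro-3-formyl-6-methylbenzoate | Cc1cc(F)c(C=O)c(F)c1C(=O)OC(C)(C)C | intermediate
5 | tert-butyl 2-fluoro-3-formyl-6-methyl-4-[(2-nitrophenyl)methoxy]benzoate | Cc1cc(OCc2ccccc2[N+](=O)[O-])c(C=O)c(F)c1C(=O)OC(C)(C)C | intermediate
6 | 3,3-diethoxyprop-1-yne | C#CC(OCC)OCC | starting material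
7 | lithium 3,3-diethoxyprop-1-yn-1-ide | [Li]C#CC(OCC)OCC | intermediate
8 | lithium 4,4-diethoxybut-2-ynoate | [Li]OC(=O)C#CC(OCC)OCC | intermediate
9 | trimethylsilyl 4,4-diethoxybut-2-ynoate | CCOC(OCC)C#CC(=O)O[Si](C)(C)C | intermediate
10 | 3-bromo-4-hydroxyfuran-2(5H)-one (α-bromotetronic acid) | O=C1OCC(O)=C1Br | starting material
11 | 3-bromo-4-(methoxymethoxy)furan-2(5H)-one | COCOC1=C(Br)C(=O)OC1 | intermediate
12 | 3-bromo-4-(methoxymethoxy)-2-[(trimethylsilyl)oxy]furan | COCOc1coc(O[Si](C)(C)C)c1Br | intermediate
13 | trimethylsilyl 6-bromo-3-(diethoxymethyl)-5-(methoxymethoxy)-1-[(trimethylsilyl)oxy]-7-oxabicyclo[2.2.1]hepta-2,5-diene-2-carboxylate (racemic) | CCOC(OCC)C1=C(C(=O)O[Si](C)(C)C)C2(O[Si](C)(C)C)OC1C(OCOC)=C2Br | intermediate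
14 | trimethylsilyl 3-bromo-6-(diethoxymethyl)-5-hydroxy-4-(methoxymethoxy)-2-[(trimethylsilyl)oxy]benzoate | CCOC(OCC)c1c(O)c(OCOC)c(Br)c(O[Si](C)(C)C)c1C(=O)O[Si](C)(C)C | intermediate
15 | 3-bromo-6-(diethoxymethyl)-2,5-dihydroxy-4-(methoxymethoxy)benzoic acid | CCOC(OCC)c1c(O)c(OCOC)c(Br)c(O)c1C(=O)O | intermediate
16 | 6-bromo-3-ethoxy-4,7-dihydroxy-5-(methoxymethoxy)-2-benzofuran-1(3H)-one (racemic) | CCOC1OC(=O)c2c(O)c(Br)c(OCOC)c(O)c12 | intermediate
17 | tert-butyl 2-{[6-bromo-3-ethoxy-7-hydroxy-5-(methoxymethoxy)-1-oxo-1,3-dihydro-2-benzofuran-4-yl]oxy}-3-formyl-6-methyl-4-[(2-nitrophenyl)methoxy]benzoate (racemic) | Cc1cc(OCc2ccccc2[N+](=O)[O-])c(C=O)c(Oc2c(OCOC)c(Br)c(O)c3c2C(OCC)OC3=O)c1C(=O)OC(C)(C)C | intermediate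
18 | 2-[(6-bromo-3,5,7-trihydroxy-1-oxo-1,3-dihydro-2-benzofuran-4-yl)oxy]-3-formyl-6-methyl-4-[(2-nitrophenyl)methoxy]benzoic acid (racemic lactol) | Cc1cc(OCc2ccccc2[N+](=O)[O-])c(C=O)c(Oc2c(O)c(Br)c(O)c3c2C(O)OC3=O)c1C(=O)O | intermediate
19 | bromo-depsidone with the lactol as trifluoroacetate (seven-membered lactone closed; racemic) | Brc1c(O)c2c(c3c1OC(=O)c1c(C)cc(OCc4ccccc4[N+](=O)[O-])c(C=O)c1O3)C(OC(=O)C(F)(F)F)OC2=O | intermediate
20 | bromo-depsidone (S,S)-acetal: (S)-1-(2-nitrophenyl)ethyl acetal at the (S)-lactol carbon, 2-nitrobenzyl ether on ring A, Br on ring B | Brc1c(O)c2c(c3c1OC(=O)c1c(C)cc(OCc4ccccc4[N+](=O)[O-])c(C=O)c1O3)[C@@H](O[C@@H](C)c1ccccc1[N+](=O)[O-])OC2=O | intermediate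
21 | hydroxymethyl-depsidone (S,S)-acetal (CH2OH in place of Br in 20) | OCc1c(O)c2c(c3c1OC(=O)c1c(C)cc(OCc4ccccc4[N+](=O)[O-])c(C=O)c1O3)[C@@H](O[C@@H](C)c1ccccc1[N+](=O)[O-])OC2=O | intermediate
22 | doubly caged galbinic acid (acetate of 21) | CC(=O)OCc1c(O)c2c(c3c1OC(=O)c1c(C)cc(OCc4ccccc4[N+](=O)[O-])c(C=O)c1O3)[C@@H](O[C@@H](C)c1ccccc1[N+](=O)[O-])OC2=O | intermediate
23 | galbinic acid, (S) at the lactol carbon | CC(=O)OCc1c(O)c2c(c3c1OC(=O)c1c(C)cc(O)c(C=O)c1O3)[C@@H](O)OC2=O | target

**Totals and risks**

Total step count: 10. Longest linear sequence: 7 steps (steps 4, 5, 6, 7, 8, 9, 10; the branches through steps 1–2 and through step 3 are equally long).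

Steps most likely to fail:

Step 5 (cycloaddition/aromatisation/lactonisation cascade). If the thermal Diels–Alder reaction is too slow or gives open-chain Michael products, the ring is built in the anionic manifold instead. The fallback sets out from 11 and 6. Alkyne 6 is converted with n-BuLi and allyl chloroformate into allyl 4,4-diethoxybut-2-ynoate F1. Lactone 11 is deprotonated at C-5 with LiN(SiMe3)2 in THF at −78 °C and added to F1. Michael addition is followed by Claisen-type closure of the vinyl anion onto the lactone carbonyl with ring opening (a Hauser–Kraus-type annulation) and gives allyl 3-bromo-6-(diethoxymethyl)-2,5-dihydroxy-4-(methoxymethoxy)benzoate F2. Pd(PPh3)4 and morpholine remove the allyl group, and the route is rejoined at hydroxy acid 15, which is closed to 16 with PPTS in ethanol.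

Step 6 (formation of a tetra-ortho-substituted diaryl ether). If the tert-butyl ester blocks the substitution, the electrophile is changed to the carboxylate. The fallback sets out from 5. TFA cleaves the ester to 2-fluoro-3-formyl-6-methyl-4-[(2-nitrophenyl)methoxy]benzoic acid F3. Its cesium salt is coupled with 16 (Cs2CO3, DMSO), where the small carboxylate and cation bridging favour attack at the neighbouring fluorine, to give 2-{[6-bromo-3-ethoxy-7-hydroxy-5-(methoxymethoxy)-1-oxo-1,3-dihydro-2-benzofuran-4-yl]oxy}-3-formyl-6-methyl-4-[(2-nitrophenyl)methoxy]benzoic acid F4. F4 is taken into the aqueous TFA stage of step 7 and the route is rejoined at 18.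

Step 7 (three events in one pot and an unselective acetal centre). If TFAA lactonisation in the presence of the free lactol is messy, the order is reversed. The fallback sets out from 17. Aqueous TFA gives 18, which is isolated and acetalised with (S)-1-(2-nitrophenyl)ethanol (camphorsulfonic acid, 4 Å MS) to the seco-acid (S,S)-acetal F5, with the epimers separated at this stage. The seven-membered lactone is then closed under Mukaiyama conditions (2-chloro-1-methylpyridinium iodide, Et3N, CH2Cl2, high dilution), and the route is rejoined at 20.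

**Further compounds**

F1 | step 5 | allyl 4,4-diethoxybut-2-ynoate | CCOC(OCC)C#CC(=O)OCC=C
F2 | step 5 | allyl 3-bromo-6-(diethoxymethyl)-2,5-dihydroxy-4-(methoxymethoxy)benzoate | CCOC(OCC)c1c(O)c(OCOC)c(Br)c(O)c1C(=O)OCC=C
F3 | step 6 | 2-fluoro-3-formyl-6-methyl-4-[(2-nitrophenyl)methoxy]benzoic acid | Cc1cc(OCc2ccccc2[N+](=O)[O-])c(C=O)c(F)c1C(=O)O
F4 | step 6 | 2-{[6-bromo-3-ethoxy-7-hydroxy-5-(methoxymethoxy)-1-oxo-1,3-dihydro-2-benzofuran-4-yl]oxy}-3-formyl-6-methyl-4-[(2-nitrophenyl)methoxy]benzoic acid (racemic) | Cc1cc(OCc2ccccc2[N+](=O)[O-])c(C=O)c(Oc2c(OCOC)c(Br)c(O)c3c2C(OCC)OC3=O)c1C(=O)O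
F5 | step 7 | seco-acid (S,S)-acetal: 18 with the lactol as (S)-1-(2-nitrophenyl)ethyl acetal, (S) at the acetal carbon | Cc1cc(OCc2ccccc2[N+](=O)[O-])c(C=O)c(Oc2c(O)c(Br)c(O)c3c2[C@@H](O[C@@H](C)c2ccccc2[N+](=O)[O-])OC3=O)c1C(=O)O
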